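**Plan**
- Retrosynthetic cuts, in order: the two O-benzyl bonds on ring A (acyl ring); the two aryl–CH3 bonds at C5 of ring A and C5 of ring B, cut together back to a dibromide; the O2–CH3 and C5–Br bonds of ring B; the depside C(=O)–O bond; on ring A the C5–Br and C3–CHO bonds.
- Forward: orsellinic acid is carried as its allyl ester to the 3-formyl-5-bromo-2,4-di-O-benzyl acid, which is esterified at O4 of Evernyl; ring B is brominated at C5 and methylated at O2; both bromines are exchanged for methyl in one palladium-catalysed operation; hydrogenolysis frees the phenols.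
- Enabling feature: both benzene rings are hexasubstituted, and the methyls on C5 of ring A and C5 of ring B sit on the one carbon each orsellinate-type ring leaves open, ortho/para to ring oxygen, so bromine can only enter there before being replaced by CH3.
- Both rings are bought; no ring is formed; the two halves are joined at the ester bond in step 6.
- The target has no stereocentre, so it is a single achiral compound and no stereochemistry has to be set.

Key step: step 9

Assumption: each ring is numbered from its carboxyl-bearing carbon (C1), ring A being the acyl ring and ring B the phenol ring; orsellinic acid and Evernyl are taken as purchasable.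

**Step 1**
Reactants: 1 orsellinic acid (2,4-dihydroxy-6-methylbenzoic acid)
Product: 2 allyl 2,4-dihydroxy-6-methylbenzoate
Conditions: allyl bromide (1.1 equiv), KHCO3, DMF, rt
Reagents that add atoms: allyl bromide, C=CCBr
Why: SN2 O-alkylation of the carboxylate: hydrogencarbonate deprotonates only the carboxylic acid, so the phenols are not alkylated, and the allyl ester is chosen because it can later be removed under neutral conditions in the presence of C–Br, CHO and benzyl ethers.

**Step 2**
Reactants: 2 allyl 2,4-dihydroxy-6-methylbenzoate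
Product: 4 allyl 3-formyl-2,4-dihydroxy-6-methylbenzoate, via chloro(methoxy)methyl arene 3 (not isolated)
Conditions: Cl2CHOMe, TiCl4, CH2Cl2, 0 °C; then 1 M HCl
Reagents that add atoms: dichloromethyl methyl ether, COC(Cl)Cl; water, O
Why: Rieche formylation: C3 is ortho to both oxygens and so is reached from either titanium phenoxide, whereas C5 is ortho to only one and is flanked by the C6 methyl; hydrolysis of 3 on work-up gives the aldehyde, and any C5 isomer is removed by crystallisation or chromatography.

**Step 3**
Reactants: 4 allyl 3-formyl-2,4-dihydroxy-6-methylbenzoate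
Product: 5 allyl 5-bromo-3-formyl-2,4-dihydroxy-6-methylbenzoate
Conditions: NBS (1.05 equiv), MeCN, 0 °C to rt, dark
Reagents that add atoms: N-bromosuccinimide, O=C1CCC(=O)N1Br
Why: Electrophilic aromatic bromination at the last free ring carbon, C5, which is ortho to O4–H and para to O2–H; one equivalent of NBS in the dark leaves the electron-poor allyl alkene, the aldehyde and the benzylic methyl untouched.

**Step 4**
Reactants: 5 allyl 5-bromo-3-formyl-2,4-dihydroxy-6-methylbenzoate
Product: 7 allyl 2,4-bis(benzyloxy)-5-bromo-3-formyl-6-methylbenzoate, via 4-O-benzyl monoether 6 (not isolated)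
Conditions: BnBr (2.5 equiv), K2CO3, cat. Bu4NI, DMF, 60 °C
Reagents that add atoms: benzyl bromide, BrCc1ccccc1
Why: Williamson ether synthesis: carbonate in DMF breaks the hydrogen bonds of both phenols and the phenoxides are alkylated by the reactive benzylic halide (O4 first, then the more enclosed O2), the non-enolisable aldehyde and the hindered allyl ester being inert to carbonate; the benzyl caps ensure that no salicylate-type phenoxide can later expel ring B.

**Step 5**
Reactants: 7 allyl 2,4-bis(benzyloxy)-5-bromo-3-formyl-6-methylbenzoate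
Product: 8 2,4-bis(benzyloxy)-5-bromo-3-formyl-6-methylbenzoic acid
Conditions: Pd(PPh3)4 (5 mol %), morpholine (3 equiv), THF, rt; dilute HCl work-up
Reagents that add atoms: none
Why: Tsuji–Trost deallylation: Pd(0) ionises the allyl ester to a π-allyl complex that morpholine intercepts, so the di-ortho-substituted carboxyl is freed without attack at its shielded carbonyl and without hydroxide near the aldehyde, and at room temperature Pd(PPh3)4 does not insert into the hindered, electron-rich C–Br bond.

**Step 6**
Reactants: 8 2,4-bis(benzyloxy)-5-bromo-3-formyl-6-methylbenzoic acid; 9 Evernyl (methyl 2,4-dihydroxy-3,6-dimethylbenzoate)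
Product: 11 methyl 4-{[2,4-bis(benzyloxy)-5-bromo-3-formyl-6-methylbenzoyl]oxy}-2-hydroxy-3,6-dimethylbenzoate, via mixed trifluoroacetic anhydride 10 (not isolated)
Conditions: TFAA (4 equiv), toluene, 0 °C to rt
Reagents that add atoms: none
Why: Esterification through the mixed carboxylic–trifluoroacetic anhydride 10, the usual way to join 2,6-disubstituted 2,4-dialkoxybenzoic acids to phenols: the small, strongly activated acyl donor tolerates its two ortho groups, O4 of 9 has only one ortho substituent, and O2–H of 9 stays out because it is hydrogen-bonded to its ester carbonyl and flanked on both sides.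

**Step 7**
Reactants: 11 methyl 4-{[2,4-bis(benzyloxy)-5-bromo-3-formyl-6-methylbenzoyl]oxy}-2-hydroxy-3,6-dimethylbenzoate
Product: 12 methyl 4-{[2,4-bis(benzyloxy)-5-bromo-3-formyl-6-methylbenzoyl]oxy}-5-bromo-2-hydroxy-3,6-dimethylbenzoate
Conditions: NBS (1.05 equiv), MeCN, 0 °C to rt, dark
Reagents that add atoms: N-bromosuccinimide, O=C1CCC(=O)N1Br
Why: Electrophilic aromatic bromination: ring B C5 is the only unsubstituted carbon on either core ring and lies para to the free O2–H, whereas ring A is fully substituted and the benzyl phenyl rings are unactivated towards NBS.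

**Step 8**
Reactants: 12 methyl 4-{[2,4-bis(benzyloxy)-5-bromo-3-formyl-6-methylbenzoyl]oxy}-5-bromo-2-hydroxy-3,6-dimethylbenzoate
Product: 13 methyl 4-{[2,4-bis(benzyloxy)-5-bromo-3-formyl-6-methylbenzoyl]oxy}-5-bromo-2-methoxy-3,6-dimethylbenzoate
Conditions: MeI (3 equiv), K2CO3, DMF, 40 °C
Reagents that add atoms: iodomethane, CI
Why: Williamson O-methylation of the only free hydroxyl, the ester-chelated O2–H of ring B; with both ring A oxygens capped the depside cannot fragment through a phenoxide, and the di-ortho-substituted ester carbonyls resist carbonate.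

**Step 9**
Reactants: 13 methyl 4-{[2,4-bis(benzyloxy)-5-bromo-3-formyl-6-methylbenzoyl]oxy}-5-bromo-2-methoxy-3,6-dimethylbenzoate
Product: 16 methyl 4-{[2,4-bis(benzyloxy)-3-formyl-5,6-dimethylbenzoyl]oxy}-2-methoxy-3,5,6-trimethylbenzoate, via ring-A monomethyl bromide 14 (not isolated), via ring-B monomethyl bromide 15 (not isolated)
Conditions: MeB(OH)2 (6 equiv), Pd(OAc)2 (10 mol %), SPhos (20 mol %), K3PO4 (6 equiv), degassed toluene/H2O 20:1, 100 °C
Reagents that add atoms: methylboronic acid, CB(O)O
Why: Each C–Br bond of 13 undergoes oxidative addition to SPhos-ligated Pd(0), bromide is exchanged for hydroxide or phosphate, methyl is transferred from the methylboronate and C(sp2)–CH3 reductive elimination follows, the cycle running once at ring A C5 and once at ring B C5 through the monomethyl bromides 14 and 15. The closest known reaction type is the Suzuki–Miyaura methylation of doubly ortho-substituted aryl bromides with methylboronic acid and a dialkylbiarylphosphine. No ring is closed and no stereocentre is created, so neither a closure mode nor stereocontrol arises. The step needs insertion into the two hindered C–Br bonds and not into the acyl C–O bond, with the aldehyde and both esters untouched: Pd(0)/phosphine does not insert into aryl esters under these conditions, the aldehyde has no α-hydrogen and does not react with methylboronic acid, and each ester carbonyl is shielded by two ortho substituents against phosphate. Because O2 and O4 of ring A are benzylated, no phenoxide can form and base-triggered expulsion of the ring B phenoxide (the ketene pathway of free salicylate aryl esters) is shut off, and a methyl ligand has no β-hydrogen, so the slow steps at the crowded palladium cannot divert by β-hydride elimination. Excess boronic acid in a non-polar medium keeps transmetalation faster than palladation of the neighbouring O-benzyl ring.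

**Step 10**
Reactants: 16 methyl 4-{[2,4-bis(benzyloxy)-3-formyl-5,6-dimethylbenzoyl]oxy}-2-methoxy-3,5,6-trimethylbenzoate
Product: 19 methyl 4-[(3-formyl-2,4-dihydroxy-5,6-dimethylbenzoyl)oxy]-2-methoxy-3,5,6-trimethylbenzoate (CNP0206150.0), via 2-O-benzyl monophenol 17 (not isolated), via 4-O-benzyl monophenol 18 (not isolated)
Conditions: H2 (1 atm), 10 % Pd/C, EtOAc, rt
Reagents that add atoms: none
Why: Catalytic hydrogenolysis of the two aryl benzyl ethers: benzylic C–O cleavage on Pd/C is fast in neutral ethyl acetate, whereas the aldehyde, flanked by two oxygens and hydrogen-bonded to each phenol as it is freed, should be reduced much more slowly, no C–Br bond is left to be reduced, and the reaction is stopped after two equivalents of hydrogen.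

**Compound list**
1 | orsellinic acid (2,4-dihydroxy-6-methylbenzoic acid) | Cc1cc(O)cc(O)c1C(=O)O | starting material
2 | allyl 2,4-dihydroxy-6-methylbenzoate | C=CCOC(=O)c1c(C)cc(O)cc1O | intermediate
3 | allyl 3-[chloro(methoxy)methyl]-2,4-dihydroxy-6-methylbenzoate (racemic, transient, titanium-bound) | C=CCOC(=O)c1c(C)cc(O)c(C(Cl)OC)c1O | intermediate
4 | allyl 3-formyl-2,4-dihydroxy-6-methylbenzoate | C=CCOC(=O)c1c(C)cc(O)c(C=O)c1O | intermediate
5 | allyl 5-bromo-3-formyl-2,4-dihydroxy-6-methylbenzoate | C=CCOC(=O)c1c(C)c(Br)c(O)c(C=O)c1O | intermediate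
6 | allyl 4-(benzyloxy)-5-bromo-3-formyl-2-hydroxy-6-methylbenzoate | C=CCOC(=O)c1c(C)c(Br)c(OCc2ccccc2)c(C=O)c1O | intermediate
7 | allyl 2,4-bis(benzyloxy)-5-bromo-3-formyl-6-methylbenzoate | C=CCOC(=O)c1c(C)c(Br)c(OCc2ccccc2)c(C=O)c1OCc1ccccc1 | intermediate
8 | 2,4-bis(benzyloxy)-5-bromo-3-formyl-6-methylbenzoic acid | OC(=O)c1c(C)c(Br)c(OCc2ccccc2)c(C=O)c1OCc1ccccc1 | intermediate
9 | Evernyl (methyl 2,4-dihydroxy-3,6-dimethylbenzoate) | COC(=O)c1c(C)cc(O)c(C)c1O | starting material
10 | 2,4-bis(benzyloxy)-5-bromo-3-formyl-6-methylbenzoic trifluoroacetic anhydride | FC(F)(F)C(=O)OC(=O)c1c(C)c(Br)c(OCc2ccccc2)c(C=O)c1OCc1ccccc1 | intermediate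
11 | methyl 4-{[2,4-bis(benzyloxy)-5-bromo-3-formyl-6-methylbenzoyl]oxy}-2-hydroxy-3,6-dimethylbenzoate | COC(=O)c1c(C)cc(OC(=O)c2c(C)c(Br)c(OCc3ccccc3)c(C=O)c2OCc2ccccc2)c(C)c1O | intermediate
12 | methyl 4-{[2,4-bis(benzyloxy)-5-bromo-3-formyl-6-methylbenzoyl]oxy}-5-bromo-2-hydroxy-3,6-dimethylbenzoate | COC(=O)c1c(C)c(Br)c(OC(=O)c2c(C)c(Br)c(OCc3ccccc3)c(C=O)c2OCc2ccccc2)c(C)c1O | intermediate
13 | methyl 4-{[2,4-bis(benzyloxy)-5-bromo-3-formyl-6-methylbenzoyl]oxy}-5-bromo-2-methoxy-3,6-dimethylbenzoate (di-O-benzyl dibromo nor-depside) | COC(=O)c1c(C)c(Br)c(OC(=O)c2c(C)c(Br)c(OCc3ccccc3)c(C=O)c2OCc2ccccc2)c(C)c1OC | intermediate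
14 | methyl 4-{[2,4-bis(benzyloxy)-3-formyl-5,6-dimethylbenzoyl]oxy}-5-bromo-2-methoxy-3,6-dimethylbenzoate | COC(=O)c1c(C)c(Br)c(OC(=O)c2c(C)c(C)c(OCc3ccccc3)c(C=O)c2OCc2ccccc2)c(C)c1OC | intermediate
15 | methyl 4-{[2,4-bis(benzyloxy)-5-bromo-3-formyl-6-methylbenzoyl]oxy}-2-methoxy-3,5,6-trimethylbenzoate | COC(=O)c1c(C)c(C)c(OC(=O)c2c(C)c(Br)c(OCc3ccccc3)c(C=O)c2OCc2ccccc2)c(C)c1OC | intermediate
16 | methyl 4-{[2,4-bis(benzyloxy)-3-formyl-5,6-dimethylbenzoyl]oxy}-2-methoxy-3,5,6-trimethylbenzoate | COC(=O)c1c(C)c(C)c(OC(=O)c2c(C)c(C)c(OCc3ccccc3)c(C=O)c2OCc2ccccc2)c(C)c1OC | intermediate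
17 | methyl 4-{[2-(benzyloxy)-3-formyl-4-hydroxy-5,6-dimethylbenzoyl]oxy}-2-methoxy-3,5,6-trimethylbenzoate | COC(=O)c1c(C)c(C)c(OC(=O)c2c(C)c(C)c(O)c(C=O)c2OCc2ccccc2)c(C)c1OC | intermediate
18 | methyl 4-{[4-(benzyloxy)-3-formyl-2-hydroxy-5,6-dimethylbenzoyl]oxy}-2-methoxy-3,5,6-trimethylbenzoate | COC(=O)c1c(C)c(C)c(OC(=O)c2c(C)c(C)c(OCc3ccccc3)c(C=O)c2O)c(C)c1OC | intermediate
19 | methyl 4-[(3-formyl-2,4-dihydroxy-5,6-dimethylbenzoyl)oxy]-2-methoxy-3,5,6-trimethylbenzoate (CNP0206150.0) | COC(=O)c1c(C)c(C)c(OC(=O)c2c(C)c(C)c(O)c(C=O)c2O)c(C)c1OC | target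

**Step count**
Total: 10 steps. Longest linear sequence: 10 steps (1 to 19); Evernyl 9 enters at step 6.

**Steps most likely to fail**

Step 9. The catalyst may stall after one methyl transfer, or the C–Br bonds at the two doubly flanked carbons may be reduced instead of methylated, or palladium may attack the neighbouring benzyl ring. The fallback sets out from 8 and 9 and returns at 16. It places the two methyl groups on the separate halves before esterification, one of them without cross-coupling. Acid 8 alone, as its potassium salt, is methylated with the catalyst system of step 9; with no depside ester present, base and temperature can be raised freely. This gives 2,4-bis(benzyloxy)-3-formyl-5,6-dimethylbenzoic acid F1. Evernyl 9 is formylated at its only free carbon, C5 (Cl2CHOMe, TiCl4), to methyl 5-formyl-2,4-dihydroxy-3,6-dimethylbenzoate F2. Ionic hydrogenation of that aldehyde (Et3SiH, TFA) gives methyl 2,4-dihydroxy-3,5,6-trimethylbenzoate F3. F1 and F3 are joined with TFAA as in step 6 to methyl 4-{[2,4-bis(benzyloxy)-3-formyl-5,6-dimethylbenzoyl]oxy}-2-hydroxy-3,5,6-trimethylbenzoate F4, and O-methylation as in step 8 gives 16.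

Step 6. Acyl transfer at the di-ortho-substituted, electron-poor carbonyl may be slower than trifluoroacetylation of the phenol or acid-induced loss of a benzyl group. The fallback sets out from 8 and returns at 11. It replaces acid-mediated mixed-anhydride activation by a preformed acyl chloride and an anionic nucleophile. Oxalyl chloride with catalytic DMF (CH2Cl2, 0 °C to rt) converts 8 into 2,4-bis(benzyloxy)-5-bromo-3-formyl-6-methylbenzoyl chloride F5. This is added to the monosodium phenoxide of 9 (NaH, 1 equiv, THF, 0 °C to rt); the more acidic, non-chelated O4 carries the charge, so 11 should result.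

Step 2. The formyl group may be delivered partly or mainly to C5 instead of C3, and the isomers may be hard to separate. The fallback sets out from 2 and returns at 5. It reverses the order of the two substitutions so that bromine acts as the blocking group. NBS brominates 2 para to the chelated O2–H to give allyl 5-bromo-2,4-dihydroxy-6-methylbenzoate F6. Rieche formylation then has only C3 left and gives 5 directly.

**Further compounds**
F1 | step 9 | 2,4-bis(benzyloxy)-3-formyl-5,6-dimethylbenzoic acid | OC(=O)c1c(C)c(C)c(OCc2ccccc2)c(C=O)c1OCc1ccccc1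
F2 | step 9 | methyl 5-formyl-2,4-dihydroxy-3,6-dimethylbenzoate | COC(=O)c1c(C)c(C=O)c(O)c(C)c1O
F3 | step 9 | methyl 2,4-dihydroxy-3,5,6-trimethylbenzoate | COC(=O)c1c(C)c(C)c(O)c(C)c1O
F4 | step 9 | methyl 4-{[2,4-bis(benzyloxy)-3-formyl-5,6-dimethylbenzoyl]oxy}-2-hydroxy-3,5,6-trimethylbenzoate | COC(=O)c1c(C)c(C)c(OC(=O)c2c(C)c(C)c(OCc3ccccc3)c(C=O)c2OCc2ccccc2)c(C)c1O
F5 | step 6 | 2,4-bis(benzyloxy)-5-bromo-3-formyl-6-methylbenzoyl chloride | ClC(=O)c1c(C)c(Br)c(OCc2ccccc2)c(C=O)c1OCc1ccccc1
F6 | step 2 | allyl 5-bromo-2,4-dihydroxy-6-methylbenzoate | C=CCOC(=O)c1c(C)c(Br)c(O)cc1O
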